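The flavanone is disconnected across ring C at O1–C2 and C3–C4. The feature exploited is that O1, C8a, C4a and C4 form the oxadiene of an ortho-quinone methide of ring A, while C2–C3, carrying ring B on C2, is a styrene activated by the para oxygen of the chromene. A single enantioselective, acid-catalysed oxa-[4+2] cycloaddition closes ring C, makes both bonds and sets C2 as S. Its precursors are a bis-silylated 2,4,6-trihydroxybenzaldehyde with one free ortho hydroxyl, trimethyl orthoformate, and 2,2-dimethyl-8-prenyl-6-vinylchromene; the 4-methoxy group of the adduct is then oxidised to the ketone and the silyl ethers are removed.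

Key step: step 6

Assumption: the sense of induction of the chiral acid cannot be predicted with confidence. The catalyst enantiomer that gives the (2S,4S) adduct is meant; the first run would show which one this is.

Remark: the chromene ring is built through the propargyl ether and a thermal rearrangement (steps 3 and 4) instead of a one-step condensation with prenal. The phenol is deactivated by its para formyl group, and a second aldehyde in the flask would compete.

Step 1
Reactants: 1 2,4,6-trihydroxybenzaldehyde
Product: 2 2-hydroxy-4,6-bis(tert-butyldimethylsilyloxy)benzaldehyde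
Conditions: TBSCl (2.1 equiv), imidazole, DMF, 0 °C to rt
Reagents that add atoms: tert-butyldimethylsilyl chloride (TBSCl), CC(C)(C)[Si](C)(C)Cl
Why: Silyl ether formation with two equivalents of reagent should cap the 4-hydroxyl and one of the two equivalent ortho hydroxyls, leaving the last hydroxyl free because it is held in a hydrogen bond to the formyl oxygen.

Step 2
Reactants: 3 4-hydroxybenzaldehyde; 4 prenyl bromide
Product: 5 4-hydroxy-3-(3-methylbut-2-enyl)benzaldehyde
Conditions: KOH (10% aq), rt
Reagents that add atoms: none
Why: C-alkylation of a phenoxide in water, where solvation of the oxygen directs the allylic bromide to carbon, should place the prenyl group ortho because para is blocked, and the neutral O-prenyl ether is removed by base extraction.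

Step 3
Reactants: 5 4-hydroxy-3-(3-methylbut-2-enyl)benzaldehyde; 6 3-chloro-3-methylbut-1-yne
Product: 7 3-(3-methylbut-2-enyl)-4-(2-methylbut-3-yn-2-yloxy)benzaldehyde
Conditions: DBU, CuCl2 (cat.), MeCN, 0 °C
Reagents that add atoms: none
Why: Copper-catalysed propargylic O-alkylation of a phenol by a tertiary propargylic chloride is reliable for electron-poor phenols, and the low temperature leaves the aldehyde and the prenyl group untouched.

Step 4
Reactants: 7 3-(3-methylbut-2-enyl)-4-(2-methylbut-3-yn-2-yloxy)benzaldehyde
Product: 8 2,2-dimethyl-8-(3-methylbut-2-enyl)-2H-chromene-6-carbaldehyde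
Conditions: xylenes, 140 °C
Reagents that add atoms: none
Why: An aromatic propargyl Claisen rearrangement to the only free ortho carbon, followed by tautomerisation, a 1,5-hydrogen shift and an oxa-6π electrocyclisation, should give the 2,2-dimethylchromene under purely thermal conditions.

Step 5
Reactants: 8 2,2-dimethyl-8-(3-methylbut-2-enyl)-2H-chromene-6-carbaldehyde
Product: 9 2,2-dimethyl-8-(3-methylbut-2-enyl)-6-vinyl-2H-chromene
Conditions: Ph3PCH3Br, KOtBu, THF, 0 °C to rt
Reagents that add atoms: methyltriphenylphosphonium bromide, C[P+](c1ccccc1)(c1ccccc1)c1ccccc1.[Br-]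
Why: Wittig methylenation of an unhindered aryl aldehyde should give the styrene, which is stored cold with a trace of BHT and used promptly because para-alkoxystyrenes polymerise.

Step 6
Reactants: 2 2-hydroxy-4,6-bis(tert-butyldimethylsilyloxy)benzaldehyde; 9 2,2-dimethyl-8-(3-methylbut-2-enyl)-6-vinyl-2H-chromene; 10 trimethyl orthoformate
Product: 13 (2S,4S)-2-[2,2-dimethyl-8-(3-methylbut-2-enyl)-2H-chromen-6-yl]-4-methoxy-5,7-bis(tert-butyldimethylsilyloxy)chroman (the 2,4-cis-4-methoxyflavan), via dimethyl acetal 11 (not isolated), via ortho-quinone methide 12 (not isolated)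
Conditions: 2 (1.2 equiv), 10 (2.5 equiv), 3,3'-bis(2,4,6-triisopropylphenyl)-1,1'-binaphthyl-2,2'-diyl hydrogen phosphate (10 mol%, enantiomer matched to the required 2S configuration), 5 Å MS, toluene, rt; then 9 (1.0 equiv), −20 °C; Et3N quench
Reagents that add atoms: none
Why: Proposed new method: the chiral acid converts 2 and 10 into acetal 11 and then, by loss of methanol assisted by the free ortho hydroxyl, into the 4-methoxy ortho-quinone methide 12, which remains hydrogen-bonded to the acid (or ion-paired to its phosphate as the oxocarbenium ion); the terminal carbon of the vinyl group of 9 attacks the exocyclic carbon (C3–C4) while the quinone methide oxygen closes on the developing para-alkoxybenzyl cation (O1–C2), in a concerted but asynchronous inverse-demand oxa-[4+2] cycloaddition that restores the aromaticity of ring A. The closest known reactions are the achiral acid-catalysed three-component coupling of salicylaldehydes, orthoformates and styrenes to 2,4-cis-4-alkoxyflavans and chiral phosphoric acid-catalysed cycloadditions of ortho-quinone methides with alkenes that carry a hydrogen-bond donor; the enantioselective intermolecular reaction with a donor-free styrene is not established. Ring C closes by [4+2] annulation, four atoms (O1, C8a, C4a, C4) coming from 12 and two (C2, C3) from the vinyl group. C4 is set by the face of 12 left open by the 3,3'-aryl groups of the bound phosphate and C2 by the endo approach of ring B relative to that face, which should give the 2,4-cis (2S,4S) adduct; the cis isomer is separated from any trans isomer before step 7, because a trans isomer formed on the same C4 face would carry 2R. The step needs site selectivity for the vinyl group, secured by its para-oxygen activation and unhindered terminus, whereas the chromene alkene is disubstituted next to a quaternary carbon and the prenyl alkene is trisubstituted and not conjugated to an arene; the same polarisation fixes the regiochemistry (aryl on C2).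

Step 7
Reactants: 13 (2S,4S)-2-[2,2-dimethyl-8-(3-methylbut-2-enyl)-2H-chromen-6-yl]-4-methoxy-5,7-bis(tert-butyldimethylsilyloxy)chroman
Product: 15 (2S)-2-[2,2-dimethyl-8-(3-methylbut-2-enyl)-2H-chromen-6-yl]-5,7-bis(tert-butyldimethylsilyloxy)chroman-4-one, via hemiketal 14 (not isolated)
Conditions: DDQ (2,3-dichloro-5,6-dicyano-1,4-benzoquinone, 1.1 equiv), CH2Cl2/pH 7 phosphate buffer (10:1), 0 °C
Reagents that add atoms: water, O
Why: Oxidative cleavage of an electron-rich benzylic methyl ether, in which DDQ abstracts hydride from C4–H (activated by the methoxy oxygen and the three ortho/para oxygens of ring A), water adds and hemiketal 14 loses methanol, should outrun attack at C2–H (whose oxygen is a weaker, aryl-conjugated donor) and at the prenyl CH2 (no free ortho phenol), so C2 stays S.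

Step 8
Reactants: 15 (2S)-2-[2,2-dimethyl-8-(3-methylbut-2-enyl)-2H-chromen-6-yl]-5,7-bis(tert-butyldimethylsilyloxy)chroman-4-one
Product: 16 (2S)-5,7-dihydroxy-2-[2,2-dimethyl-8-(3-methylbut-2-enyl)-2H-chromen-6-yl]chroman-4-one (target)
Conditions: Et3N·3HF, THF, 0 °C to rt
Reagents that add atoms: none
Why: Fluoride cleavage of aryl silyl ethers under weakly acidic, non-basic conditions should free both phenols while avoiding the base-induced ring opening to the chalcone that would racemise C2.

Compound list
1 | 2,4,6-trihydroxybenzaldehyde | O=Cc1c(O)cc(O)cc1O | starting material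
2 | 2-hydroxy-4,6-bis(tert-butyldimethylsilyloxy)benzaldehyde | O=Cc1c(O)cc(O[Si](C)(C)C(C)(C)C)cc1O[Si](C)(C)C(C)(C)C | intermediate
3 | 4-hydroxybenzaldehyde | O=Cc1ccc(O)cc1 | starting material
4 | prenyl bromide (1-bromo-3-methylbut-2-ene) | CC(C)=CCBr | starting material
5 | 4-hydroxy-3-(3-methylbut-2-enyl)benzaldehyde | O=Cc1ccc(O)c(CC=C(C)C)c1 | intermediate
6 | 3-chloro-3-methylbut-1-yne | C#CC(C)(C)Cl | starting material
7 | 3-(3-methylbut-2-enyl)-4-(2-methylbut-3-yn-2-yloxy)benzaldehyde | C#CC(C)(C)Oc1ccc(C=O)cc1CC=C(C)C | intermediate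
8 | 2,2-dimethyl-8-(3-methylbut-2-enyl)-2H-chromene-6-carbaldehyde | O=Cc1cc(CC=C(C)C)c2OC(C)(C)C=Cc2c1 | intermediate
9 | 2,2-dimethyl-8-(3-methylbut-2-enyl)-6-vinyl-2H-chromene | C=Cc1cc(CC=C(C)C)c2OC(C)(C)C=Cc2c1 | intermediate
10 | trimethyl orthoformate | COC(OC)OC | starting material
11 | 2-(dimethoxymethyl)-3,5-bis(tert-butyldimethylsilyloxy)phenol (dimethyl acetal of 2) | COC(OC)c1c(O)cc(O[Si](C)(C)C(C)(C)C)cc1O[Si](C)(C)C(C)(C)C | intermediate
12 | 6-(methoxymethylidene)-3,5-bis(tert-butyldimethylsilyloxy)cyclohexa-2,4-dien-1-one (ortho-quinone methide, exocyclic alkene geometry not assigned) | COC=C1C(=O)C=C(O[Si](C)(C)C(C)(C)C)C=C1O[Si](C)(C)C(C)(C)C | intermediate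
13 | (2S,4S)-2-[2,2-dimethyl-8-(3-methylbut-2-enyl)-2H-chromen-6-yl]-4-methoxy-5,7-bis(tert-butyldimethylsilyloxy)chroman (2,4-cis) | CC(C)=CCc1cc([C@@H]2C[C@H](OC)c3c(O[Si](C)(C)C(C)(C)C)cc(O[Si](C)(C)C(C)(C)C)cc3O2)cc2c1OC(C)(C)C=C2 | intermediate
14 | (2S)-2-[2,2-dimethyl-8-(3-methylbut-2-enyl)-2H-chromen-6-yl]-4-methoxy-5,7-bis(tert-butyldimethylsilyloxy)chroman-4-ol (hemiketal, C4 not defined) | CC(C)=CCc1cc([C@@H]2CC(O)(OC)c3c(O[Si](C)(C)C(C)(C)C)cc(O[Si](C)(C)C(C)(C)C)cc3O2)cc2c1OC(C)(C)C=C2 | intermediate
15 | (2S)-2-[2,2-dimethyl-8-(3-methylbut-2-enyl)-2H-chromen-6-yl]-5,7-bis(tert-butyldimethylsilyloxy)chroman-4-one | CC(C)=CCc1cc([C@@H]2CC(=O)c3c(O[Si](C)(C)C(C)(C)C)cc(O[Si](C)(C)C(C)(C)C)cc3O2)cc2c1OC(C)(C)C=C2 | intermediate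
16 | (2S)-5,7-dihydroxy-2-[2,2-dimethyl-8-(3-methylbut-2-enyl)-2H-chromen-6-yl]chroman-4-one | CC(C)=CCc1cc([C@@H]2CC(=O)c3c(O)cc(O)cc3O2)cc2c1OC(C)(C)C=C2 | target

Total step count: 8. Longest linear sequence: 7 steps (steps 2 to 8, from 4-hydroxybenzaldehyde); step 1 is a one-step branch.

Steps most likely to fail

Step 6. The chiral acid may give insufficient facial control at C2, since the styrene has no group to bind the phosphate. The 2,4-cis preference may also be weak, and the styrene may oligomerise or react at another alkene. The fallback uses the classical chalcone route: it sets out from aldehyde 8 and rejoins the route at target 16. Claisen–Schmidt condensation of 8 with commercial 2'-hydroxy-4',6'-bis(methoxymethoxy)acetophenone (KOH, EtOH/H2O, rt) should give the (E)-2'-hydroxy-4',6'-bis(methoxymethoxy)chalcone F1 carrying ring B. NaOAc in refluxing EtOH should close it by intramolecular oxa-Michael addition to the racemic 5,7-bis(methoxymethoxy)flavanone F2. HCl in MeOH at 40 °C should remove the acetals to give the racemic flavanone F3. Preparative HPLC on a chiral stationary phase then delivers 16.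

Step 7. Hydride abstraction may occur at C2–H or at the benzylic-allylic CH2 of the prenyl group instead of C4–H, or the ketone may be oxidised further to the flavone. The fallback avoids a hydride-abstracting oxidant: it sets out from 13 and rejoins at 15. Mild acid hydrolysis (pyridinium p-toluenesulfonate, THF/H2O, rt) should exchange the activated benzylic methoxy group for hydroxyl through the stabilised C4 cation, giving the (2S)-flavan-4-ol F4 as C4 epimers. MnO2 in CH2Cl2 at rt should then oxidise this electron-rich benzylic alcohol to 15.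

Step 2. O-alkylation and double C-alkylation may outcompete the single ortho C-prenylation. The fallback moves the prenyl group by a sigmatropic shift: it sets out from 3 and rejoins at 5. O-alkylation of 3 with 6 (DBU, CuCl2 cat., MeCN, 0 °C) should give 4-(2-methylbut-3-yn-2-yloxy)benzaldehyde F5. Semi-hydrogenation (H2, Pd/CaCO3 poisoned with Pb(OAc)2, quinoline, EtOAc) should give 4-(2-methylbut-3-en-2-yloxy)benzaldehyde F6. An aromatic Claisen rearrangement (toluene, 110 °C) then transfers the allyl unit to the ortho carbon with allylic transposition, giving 5.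

Further compounds
F1 | step 6 | (E)-1-[2-hydroxy-4,6-bis(methoxymethoxy)phenyl]-3-[2,2-dimethyl-8-(3-methylbut-2-enyl)-2H-chromen-6-yl]prop-2-en-1-one | COCOc1cc(O)c(C(=O)/C=C/c2cc(CC=C(C)C)c3OC(C)(C)C=Cc3c2)c(OCOC)c1
F2 | step 6 | racemic 2-[2,2-dimethyl-8-(3-methylbut-2-enyl)-2H-chromen-6-yl]-5,7-bis(methoxymethoxy)chroman-4-one | COCOc1cc(OCOC)c2C(=O)CC(c3cc(CC=C(C)C)c4OC(C)(C)C=Cc4c3)Oc2c1
F3 | step 6 | racemic 5,7-dihydroxy-2-[2,2-dimethyl-8-(3-methylbut-2-enyl)-2H-chromen-6-yl]chroman-4-one | CC(C)=CCc1cc(C2CC(=O)c3c(O)cc(O)cc3O2)cc2c1OC(C)(C)C=C2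
F4 | step 7 | (2S)-2-[2,2-dimethyl-8-(3-methylbut-2-enyl)-2H-chromen-6-yl]-5,7-bis(tert-butyldimethylsilyloxy)chroman-4-ol (C4 epimers) | CC(C)=CCc1cc([C@@H]2CC(O)c3c(O[Si](C)(C)C(C)(C)C)cc(O[Si](C)(C)C(C)(C)C)cc3O2)cc2c1OC(C)(C)C=C2
F5 | step 2 | 4-(2-methylbut-3-yn-2-yloxy)benzaldehyde | C#CC(C)(C)Oc1ccc(C=O)cc1
F6 | step 2 | 4-(2-methylbut-3-en-2-yloxy)benzaldehyde | C=CC(C)(C)Oc1ccc(C=O)cc1
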